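Of the constants of this flask, the readings give two ratios without any rate law, target over starting material and one lumped ratio, so start at the two ends of the delta run, which is the very flask asked about, followed so far.

all flasks: starting material 20 mM; catalyst 100 µM

| run | temperature | remark | time |
|---|---|---|---|
| delta | 80 °C | the very flask that is asked about, followed so far |  |
| theta | 75 °C | run made earlier |  |
| flask | 80 °C |  | 3.0 h |

- delta (time / min: target / %, starting material / %): 8.00: 59.7, 20.8; 20.0: 47.2, 16.4; 40.0: 36.1, 11.9; 60.0: 29.9, 10.0; 80.0: 27.0, 8.8; 120: 23.6, 7.9; 150: 23.1, 7.4
- theta (time / min: target / %, starting material / %): 8.00: 63.1, 20.3; 20.0: 50.4, 16.5; 40.0: 39.2, 12.8; 60.0: 32.1, 10.4; 80.0: 26.7, 8.4; 120: 20.8, 6.8; 150: 19.1, 5.9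

(each reading ± 0.3 percentage points)

- south-east: at 3.0 h add catalyst, 100 % of the amount charged, then wait 6.0 h
- south-west: at 3.0 h take out 90 % of the target then present, then wait 6.0 h
- north-east: at 3.0 h raise the temperature by 25 K, then wait 6.0 h
- north-west: change nothing and wait 6.0 h more

- removed target is counted in
- additions bring no volume worth counting

* target, in percent of the starting material first charged, at 3.0 h
* the option that brings most further target ("none" if no option brings more than 2 percentage points) (south-east / south-west / north-east / north-west / none)
* target present, with what was taken out counted in, in percent of the starting material first charged, after south-west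
* target present, with what was taken out counted in, in percent of the starting material first charged, after north-west

At the early end, target over starting material is 2.87 at 8.00 min and 3.12 at 150 min, so the two move as a pair. At the late end, target falls by just 0.5 percentage points between the last two readings, yet the pair holds 30.5 % of the charge. The rest sits somewhere unseen.

Joining the ends, I read this flask as under thermodynamic control, not kinetic control, and fold it into one number. 0.300 is the target odds, target divided by the rest of the charge at the last delta reading. It works like an overall equilibrium constant.

The odds give a target share of 23.1 %, which is my answer for now, and waiting should hold it there. A catalyst shifts no equilibrium, so I expect nothing from adding more. Taking out 90 % of the target removes 20.8 % of the charge. What stays re-divides at the same odds, giving 39.1 % with the removed part counted in.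

Is one number enough? Not for heat. The theta run ends at odds of 0.236, lower than delta's, and it is still falling, so I take the factor 1.27 per step between the two runs as a low estimate. The rise is 5 such steps. Extrapolated straight, that gives odds of 1.00 and target 50.0 %, a larger gain than south-west's. I choose north-east.

The forecast says 22.8 % now, 22.5 % after north-west, 24 % after south-west and none for best, on the ground that “by 3 h only about 1.5% of the catalyst survives”; on south-west and best it parts from my reckoning.

The flask gives 22.7 % at 3.0 h, 22.4 % after north-west and 38.3 % after south-west. Its best option is north-east, worth 33 points, against 16 points for south-west and −0.24 points for south-east.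

    starting material ⇌ target (K = 3.00, k = 0.0262 s⁻¹, Ea = 107 kJ mol⁻¹, ΔH = −8.00 kJ mol⁻¹)
    target + catalyst ⇌ isomer of the product A + catalyst, rate k2*[catalyst]*[target] forward; the back reaction follows from the equilibrium constant (K = 0.789, k = 8.07 L mol⁻¹ s⁻¹, Ea = 65.0 kJ mol⁻¹, ΔH = −65.0 kJ mol⁻¹)
    isomer of the product A ⇌ isomer of the product B (K = 2.96, k = 0.00109 s⁻¹, Ea = 117 kJ mol⁻¹, ΔH = −41.0 kJ mol⁻¹)
    (constants at 80 °C)

Catalyst stands at 100 % at 180 min. The odds 0.300 gave 39.1 % for south-west, 0.80 points above the flask.

On the neighbour at 95 °C, 3 steps up, the odds reach 0.619, so my low estimate for target is 38.2 %. The computed flask gives 44.9 %, more than that estimate.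

The earlier runs and the new flask are simulated on assumed constants, and the scatter is random.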